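20 mM of starting material, 22.0 mM of partner and 0.50 mM of free catalyst went into each flask, and the flasks differ in bath temperature.

| flask | starting material | partner | free catalyst | temperature | time |
|---|---|---|---|---|---|
| Wednesday's | 20 mM | 22.0 mM | 0.50 mM | 130 °C | 80 min |
| Friday's | 20 mM | 22.0 mM | 0.50 mM | 110 °C | 80 min |
| Tuesday's | 20 mM | 22.0 mM | 0.50 mM | 150 °C | 80 min |
| Saturday's | 20 mM | 22.0 mM | 0.50 mM | 90 °C | 80 min |

- the best flask by amount of target, in percent of the starting material charged; "all alike" if 1.5 percentage points covers them all (Wednesday's / Friday's / Tuesday's / Saturday's / all alike)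
- amount of target at the end, in percent of the starting material charged, Wednesday's
- amount of target at the end, in percent of the starting material charged, Friday's
- amount of target at the end, in percent of the starting material charged, Tuesday's
- amount of target at the end, in percent of the starting material charged, Saturday's

- in percentages every species weighs as the starting material in it: one homo dimer counts as two
- for a step with 2 of a species take k times the square, and two of it per event
- the constants hold at 90 °C; other temperatures follow from the activation energies and enthalpies

    starting material + free catalyst ⇌ catalyst intermediate A (K1 = 420 M⁻¹, k1 = 1740 M⁻¹ h⁻¹, Ea1 = 61.0 kJ mol⁻¹, ΔH1 = −58.0 kJ mol⁻¹)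
    catalyst intermediate A ⇌ catalyst intermediate B (K2 = 0.889, k2 = 44.5 h⁻¹, Ea2 = 113 kJ mol⁻¹, ΔH2 = −47.0 kJ mol⁻¹)
    partner + catalyst intermediate B → catalyst intermediate C (k3 = 8520 M⁻¹ h⁻¹, Ea3 = 47.0 kJ mol⁻¹)
    catalyst intermediate C ⇌ free catalyst + target (K4 = 1.65 M, k4 = 86.9 h⁻¹, Ea4 = 87.0 kJ mol⁻¹, ΔH4 = −39.0 kJ mol⁻¹)
    2 starting material → homo dimer (k5 = 0.0702 M⁻¹ h⁻¹, Ea5 = 107 kJ mol⁻¹)
    partner + catalyst intermediate C ⇌ idle complex, settled at all times (K6 = 94.3 M⁻¹, ΔH6 = 54.0 kJ mol⁻¹)
    partner → decomposed reagent (k7 = 0.258 h⁻¹, Ea7 = 121 kJ mol⁻¹)
    (constants at 90 °C)

Note for whoever takes over Friday's flask, in its bath at 110 °C: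

1. Partner has two exits: step 3, which leads on to target through catalyst intermediate C, and step 7, which gives decomposed reagent. Both rates are first order in partner, so c(partner) cancels from their ratio, and that ratio is what we carry.

2. In Friday's flask k7 is 2.09 h⁻¹, so partner has a half-life of 19.9 min by decomposition. With K1 = 154 M⁻¹ in Friday's flask, step 1 relaxes in 0.314 min at the charged amount and step 2 in 2.25 s, much faster, so we put them at balance with the charged starting material.

3. With K2 = 0.394, that balance leaves c(catalyst intermediate B) = 0.115 mM. Step 3 keeps drawing on this intermediate, so the real value can stand lower.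

4. With k3 = 19200 M⁻¹ h⁻¹, we get 1.05 for the partner split S, the selectivity factor k3·c(catalyst intermediate B)/k7, which counts the mM of partner going through step 3 per mM decomposed. We read it as an upper figure.

5. By this estimate the split sends 51.2% of the partner through step 3, which puts Friday's target under 56.5% of the charged starting material. That is as far as our reckoning goes: it gives an upper figure, not the forecast's number.

6. At 80 min, decomposition by itself would leave 6.16% of Friday's partner, and starting material will remain.

7. Do not raise the bath. Step 7 has a higher activation energy than step 3, and steps 1 and 2 are exothermic, so in our reckoning, at these charges, S falls as the temperature rises.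

The forecast names Friday's as best, with 8.8% for Wednesday's, 34% for Friday's, 1.6% for Tuesday's and 29.5% for Saturday's. Its grounds are that target is “capped by turnover rate in the cool flasks and by the race against partner loss in the hot ones”.

The simulation gives Friday's as best, with 9.62% for Wednesday's, 35.3% for Friday's, 1.58% for Tuesday's and 30.5% for Saturday's. At 80.0 min, Friday's flask holds 0.894% of its partner and 14.7 mM of decomposed reagent. Its target over decomposed reagent reads 0.480, less than S. For Tuesday's flask at 150 °C, the same reckoning with K1 = 27.6 M⁻¹ gives S = 0.0172, and its target over decomposed reagent reads 0.0145.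

All constants were set for the occasion, and the outcome is calculated.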